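**Plan**
1. Ring numbering: O1, C2 (4-hydroxy-3,5-dimethoxyphenyl), C3, C4, C5 (3,4,5-trimethoxyphenyl). The target is the all-trans (2R,3S,4S,5R) isomer, with a pseudo-C2 axis through O1 and the midpoint of C3–C4.
2. Cuts: first O1–C2/O1–C5 (ether to 1,4-diol). C2/C5 are then raised to ketones and both CH2OH carbons to esters, and the central C3–C4 bond is cut. Two aroylacetate halves (aryl–C–C–C each) remain.
3. Forward: the halves are joined at C3–C4 without stereocontrol. One reduction then closes two γ-lactone rings (a cis-fused bicycle), hydride opens both, and the oxolane ring is closed last.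
4. Enabling feature: C3 and C4 each lie between a benzylic C–O ring carbon (C2, C5) and an exocyclic CH2OH carbon. At the keto ester level each is therefore the α-carbon of a β-keto ester and configurationally labile, and the pseudo-C2 axis makes both halves ask the same sense of one catalyst.
5. Stereochemistry: a double dynamic kinetic resolution (DKR) by asymmetric transfer hydrogenation (ATH) funnels all stereoisomers of the diketo diester into one bislactone. C2/C5 come from the catalyst and C3/C4 from syn-selective DKR. The final ring closure re-forms one benzylic centre trans, under control of C3/C4.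

Key step: step 5

Assumption: acetosyringone and ethyl 3,4,5-trimethoxybenzoylacetate are taken as commercial. The sense of induction in step 5 is extrapolated from (R,R)-TsDPEN–Ru catalysts giving (R)-1-arylalkanols and syn-α-alkyl-β-hydroxy carbonyl compounds.

Step 1
Reactants: 1 acetosyringone [1-(4-hydroxy-3,5-dimethoxyphenyl)ethanone]
Product: 2 1-[4-(benzyloxy)-3,5-dimethoxyphenyl]ethanone
Conditions: BnBr, K2CO3, DMF, 60 °C
Reagents that add atoms: benzyl bromide, BrCc1ccccc1
Why: Williamson ether synthesis at the only acidic site masks the phenol that distinguishes the two aryl rings; no stereocentre is formed.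

Step 2
Reactants: 2 1-[4-(benzyloxy)-3,5-dimethoxyphenyl]ethanone
Product: 4 ethyl 3-[4-(benzyloxy)-3,5-dimethoxyphenyl]-3-oxopropanoate, via sodium enolate 3 (not isolated)
Conditions: NaH, (EtO)2CO, THF, reflux; then AcOH, 0 °C
Reagents that add atoms: diethyl carbonate, CCOC(=O)OCC
Why: Crossed Claisen condensation of a methyl ketone enolate with the non-enolisable carbonate is driven by deprotonation of the β-keto ester to its sodium enolate, which is quenched so that the neutral keto ester can be purified free of excess base; no stereocentre is formed.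

Step 3
Reactants: 5 ethyl 3-oxo-3-(3,4,5-trimethoxyphenyl)propanoate
Product: 6 ethyl 2-chloro-3-oxo-3-(3,4,5-trimethoxyphenyl)propanoate (racemic, labile)
Conditions: NCS, Mg(ClO4)2 (cat.), EtOAc, rt
Reagents that add atoms: N-chlorosuccinimide, O=C1CCC(=O)N1Cl
Why: Electrophilic α-chlorination of the enol of a β-keto ester is routine and the acyl group deactivates the ring, chlorine is chosen because halogen transfer to a stabilised enolate is slowest for it, and the new stereocentre is labile and of no consequence.

Step 4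
Reactants: 4 ethyl 3-[4-(benzyloxy)-3,5-dimethoxyphenyl]-3-oxopropanoate; 6 ethyl 2-chloro-3-oxo-3-(3,4,5-trimethoxyphenyl)propanoate
Product: 8 diethyl 2-[4-(benzyloxy)-3,5-dimethoxybenzoyl]-3-(3,4,5-trimethoxybenzoyl)butanedioate (interconverting stereoisomers), via potassium enolate 7 (not isolated)
Conditions: KHMDS (1.0 equiv), THF, −78 → 0 °C; then 6, THF–DMF, 0 °C → rt
Reagents that add atoms: none
Why: SN2 alkylation of a stabilised enolate by an α-halo-β-keto ester, the classical entry to unsymmetrical 2,3-diacylsuccinates, forms C3–C4 as a directed cross-coupling, one equivalent of an aprotic potassium amide gives the more dissociated and more nucleophilic potassium enolate without leaving excess base or a protic shuttle for the acidic chloride, and the two new stereocentres are left uncontrolled on purpose because both remain labile until step 5.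

Step 5
Reactants: 8 diethyl 2-[4-(benzyloxy)-3,5-dimethoxybenzoyl]-3-(3,4,5-trimethoxybenzoyl)butanedioate
Product: 10 (3R,3aR,6R,6aR)-3-[4-(benzyloxy)-3,5-dimethoxyphenyl]-6-(3,4,5-trimethoxyphenyl)tetrahydrofuro[3,4-c]furan-1,4-dione (exo,exo-bislactone), via syn,syn-diol diester 9 (not isolated)
Conditions: RuCl[(R,R)-TsDPEN](p-cymene) (cat.), HCO2H/Et3N (5:2), CH2Cl2, 30 °C; crude product then PPTS (cat.), toluene, 50 °C
Reagents that add atoms: none
Why: Proposed new method: In HCO2H/Et3N the two α-carbons of 8 (future C3 and C4) epimerise freely through their enols while the Ru–H/N–H form of the (R,R)-catalyst delivers H−/H+ to each aryl ketone through the concerted six-membered outer-sphere transition state, so that under Curtin–Hammett conditions all stereoisomers of 8 should drain into the single diol 9. The closest known reaction types are the DKR–ATH of α-alkyl β-keto esters and amides and of 2-acylsuccinates with lactonisation in situ, the catalyst-controlled double ATH of 1,4-diaryl-1,4-diones, and the reduction of benzil through labile benzoin; new is that two adjacent labile centres are resolved in one operation. C2 and C5 (both R) are set by the catalyst, whose η6-arene holds the aryl group by a CH–π contact and so fixes the ketone face, and C3 and C4 are set by the faster reduction of the epimer in which the bulky other half of the succinate lies anti to the incoming hydride and the small H faces the aryl ring, which gives the syn-β-hydroxy ester on each side. Because the two halves of 8 are related by the pseudo-C2 axis, one catalyst is matched to both, the two ketones need not be told apart, and the C2-type rather than the meso-type relation should result at C3/C4. Each hydroxyl then closes a γ-lactone on the ester of the other half by 5-exo-trig addition–elimination with loss of ethanol, and the second closure is open only to the C2-type isomer because only the cis-fused 3,7-dioxabicyclo[3.3.0]octanedione with both aryl groups on the convex face is unstrained, so 10 can be freed from stereochemical errors by crystallisation. The step needs reduction to outrun Paal–Knorr dehydration to the furan and β-elimination, which the buffered medium, the low temperature and the capture of the carbinols as lactones should secure.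

Step 6
Reactants: 10 exo,exo-bislactone
Product: 11 (1R,2S,3S,4R)-1-[4-(benzyloxy)-3,5-dimethoxyphenyl]-2,3-bis(hydroxymethyl)-4-(3,4,5-trimethoxyphenyl)butane-1,4-diol
Conditions: LiAlH4, THF, 0 °C → rt; aqueous NaOH work-up
Reagents that add atoms: none
Why: Hydride reduction of lactones to diols, well known for 2,6-diaryl bislactones of this type, outruns enolisation, so all four stereocentres are carried over and C3/C4 cease to be α-carbonyl centres.

Step 7
Reactants: 11 tetrol
Product: 12 (1R,2S,3S,4R)-1-[4-(benzyloxy)-3,5-dimethoxyphenyl]-2,3-bis{[(tert-butyldiphenylsilyl)oxy]methyl}-4-(3,4,5-trimethoxyphenyl)butane-1,4-diol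
Conditions: TBDPSCl (2 equiv), imidazole, CH2Cl2–DMF, 0 °C
Reagents that add atoms: tert-butyl(chloro)diphenylsilane, CC(C)(C)[Si](Cl)(c1ccccc1)c1ccccc1
Why: Sterically controlled silylation takes the two primary hydroxyls before the hindered secondary benzylic ones and so removes the oxygens that would otherwise close the isomeric furofuran rings; no stereocentre is touched.

Step 8
Reactants: 12 bis-silylated 1,4-diol
Product: 13 (2R,3S,4S,5R)-2-[4-(benzyloxy)-3,5-dimethoxyphenyl]-3,4-bis{[(tert-butyldiphenylsilyl)oxy]methyl}-5-(3,4,5-trimethoxyphenyl)oxolane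
Conditions: TFA (cat.), CH2Cl2, 0 °C
Reagents that add atoms: none
Why: Acid-catalysed SN1 cyclodehydration of a 1,4-diaryl-1,4-butanediol closes the oxolane; the attacking carbinol keeps its R configuration, the ionised centre is re-formed trans to the bulky neighbouring CH2OSi group, and the pseudo-C2 axis makes ionisation at either end give the same all-trans product.

Step 9
Reactants: 13 protected oxolane
Product: 14 [(2R,3S,4S,5R)-2-[4-(benzyloxy)-3,5-dimethoxyphenyl]-5-(3,4,5-trimethoxyphenyl)oxolane-3,4-diyl]dimethanol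
Conditions: TBAF, THF, rt; aqueous work-up
Reagents that add atoms: none
Why: Fluoride-induced desilylation is driven by the Si–F bond and leaves ethers and stereocentres untouched.

Step 10
Reactants: 14 benzyl-protected diol
Product: 15 4-[(2R,3S,4S,5R)-3,4-bis(hydroxymethyl)-5-(3,4,5-trimethoxyphenyl)oxolan-2-yl]-2,6-dimethoxyphenol (target)
Conditions: H2 (1 atm), Pd/C, EtOAc, rt
Reagents that add atoms: none
Why: Hydrogenolysis of the aryl benzyl ether under neutral conditions is faster than cleavage of the hindered ring C–O bonds, as is usual for 2,5-diaryloxolane lignans, and touches no stereocentre.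

**Compound list**
1 | acetosyringone, 1-(4-hydroxy-3,5-dimethoxyphenyl)ethanone | CC(=O)c1cc(OC)c(O)c(OC)c1 | starting material
2 | 1-[4-(benzyloxy)-3,5-dimethoxyphenyl]ethanone | CC(=O)c1cc(OC)c(OCc2ccccc2)c(OC)c1 | intermediate
3 | sodium (Z)-enolate of 4 | CCOC(=O)/C=C(\[O-])c1cc(OC)c(OCc2ccccc2)c(OC)c1.[Na+] | intermediate
4 | ethyl 3-[4-(benzyloxy)-3,5-dimethoxyphenyl]-3-oxopropanoate | CCOC(=O)CC(=O)c1cc(OC)c(OCc2ccccc2)c(OC)c1 | intermediate
5 | ethyl 3-oxo-3-(3,4,5-trimethoxyphenyl)propanoate | CCOC(=O)CC(=O)c1cc(OC)c(OC)c(OC)c1 | starting material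
6 | ethyl 2-chloro-3-oxo-3-(3,4,5-trimethoxyphenyl)propanoate (racemic, labile) | CCOC(=O)C(Cl)C(=O)c1cc(OC)c(OC)c(OC)c1 | intermediate
7 | potassium (Z)-enolate of 4 | CCOC(=O)/C=C(\[O-])c1cc(OC)c(OCc2ccccc2)c(OC)c1.[K+] | intermediate
8 | diethyl 2-[4-(benzyloxy)-3,5-dimethoxybenzoyl]-3-(3,4,5-trimethoxybenzoyl)butanedioate (interconverting stereoisomers) | CCOC(=O)C(C(=O)c1cc(OC)c(OCc2ccccc2)c(OC)c1)C(C(=O)OCC)C(=O)c1cc(OC)c(OC)c(OC)c1 | intermediate
9 | diethyl (2R,3R)-2-{(R)-[4-(benzyloxy)-3,5-dimethoxyphenyl](hydroxy)methyl}-3-[(R)-hydroxy(3,4,5-trimethoxyphenyl)methyl]butanedioate | COc1cc([C@H](O)[C@H](C(=O)OCC)[C@@H](C(=O)OCC)[C@@H](O)c2cc(OC)c(OC)c(OC)c2)cc(OC)c1OCc1ccccc1 | intermediate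
10 | (3R,3aR,6R,6aR)-3-[4-(benzyloxy)-3,5-dimethoxyphenyl]-6-(3,4,5-trimethoxyphenyl)tetrahydrofuro[3,4-c]furan-1,4-dione | COc1cc([C@@H]2OC(=O)[C@@H]3[C@H]2C(=O)O[C@H]3c4cc(OC)c(OC)c(OC)c4)cc(OC)c1OCc5ccccc5 | intermediate
11 | (1R,2S,3S,4R)-1-[4-(benzyloxy)-3,5-dimethoxyphenyl]-2,3-bis(hydroxymethyl)-4-(3,4,5-trimethoxyphenyl)butane-1,4-diol | COc1cc([C@H](O)[C@H](CO)[C@@H](CO)[C@@H](O)c2cc(OC)c(OC)c(OC)c2)cc(OC)c1OCc1ccccc1 | intermediate
12 | (1R,2S,3S,4R)-1-[4-(benzyloxy)-3,5-dimethoxyphenyl]-2,3-bis{[(tert-butyldiphenylsilyl)oxy]methyl}-4-(3,4,5-trimethoxyphenyl)butane-1,4-diol | COc1cc([C@H](O)[C@H](CO[Si](c2ccccc2)(c2ccccc2)C(C)(C)C)[C@@H](CO[Si](c2ccccc2)(c2ccccc2)C(C)(C)C)[C@@H](O)c2cc(OC)c(OC)c(OC)c2)cc(OC)c1OCc1ccccc1 | intermediate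
13 | (2R,3S,4S,5R)-2-[4-(benzyloxy)-3,5-dimethoxyphenyl]-3,4-bis{[(tert-butyldiphenylsilyl)oxy]methyl}-5-(3,4,5-trimethoxyphenyl)oxolane | COc1cc([C@@H]2O[C@@H](c3cc(OC)c(OC)c(OC)c3)[C@H](CO[Si](c3ccccc3)(c3ccccc3)C(C)(C)C)[C@H]2CO[Si](c2ccccc2)(c2ccccc2)C(C)(C)C)cc(OC)c1OCc1ccccc1 | intermediate
14 | [(2R,3S,4S,5R)-2-[4-(benzyloxy)-3,5-dimethoxyphenyl]-5-(3,4,5-trimethoxyphenyl)oxolane-3,4-diyl]dimethanol | COc1cc([C@@H]2O[C@@H](c3cc(OC)c(OC)c(OC)c3)[C@H](CO)[C@H]2CO)cc(OC)c1OCc1ccccc1 | intermediate
15 | 4-[(2R,3S,4S,5R)-3,4-bis(hydroxymethyl)-5-(3,4,5-trimethoxyphenyl)oxolan-2-yl]-2,6-dimethoxyphenol | COc1cc([C@@H]2O[C@@H](c3cc(OC)c(OC)c(OC)c3)[C@H](CO)[C@H]2CO)cc(OC)c1O | target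

Total step count: 10. Longest linear sequence: 9 steps (1 → 15 through steps 1, 2 and 4–10).

**Steps most likely to fail**

Step 5 carries three risks.
- Hydride transfer to the hindered, electron-rich ketones may be slow enough for dehydration to the furan to compete.
- The syn preference may erode.
- Early lactonisation of the first carbinol may let the remaining labile centre be reduced from the epimer that carries the aroyl group trans to the ester on the lactone ring. That meso-type isomer cannot close the second ring.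

Fallback, from 8, returning at 10: the diketo diester is reduced without asymmetric control (NaBH4, EtOH–THF, 0 °C, then PPTS, toluene), the classical entry to such bicycles. This gives the racemic exo,exo-bislactone F1, which is purified by crystallisation. Its enantiomers are separated by preparative chromatography on a polysaccharide chiral stationary phase. Compound 10 re-enters at step 6 and the mirror-image bislactone F2 is set aside.

Step 4 may suffer from proton and halogen transfer between enolate and chloride. Self-condensation of the chloride, O-alkylation or Feist–Bénary furan formation may then erode the directed cross-coupling.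

Fallback, from 4 and 5, returning at 8: scrambling is accepted, and the bond is made by the classical oxidative coupling of mixed sodium enolates. Compound 4 and an excess of the cheap partner 5 are deprotonated together (NaH, THF) to 3 and the sodium enolate of 5 F3, and I2 is then added. Most of 4 should then end up in 8. Chromatography removes the co-formed diethyl 2,3-bis(3,4,5-trimethoxybenzoyl)butanedioate F4 and the minor diethyl 2,3-bis[4-(benzyloxy)-3,5-dimethoxybenzoyl]butanedioate F5.

Step 8 has three possible failure modes.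
- Friedel–Crafts capture of the benzylic cation by the other electron-rich ring, which gives an aryltetralin.
- Loss of a silyl group, followed by closure onto a primary oxygen.
- Incomplete trans selectivity.

Fallback, from 12, returning at 15: the benzyl ether is removed first (H2, Pd/C, EtOAc) to give the phenolic diol F6. Its free para-hydroxyl lets only the C2 carbinol ionise, under nearly neutral conditions (PPTS cat., CH2Cl2), through the p-quinone methide F7. The C5 hydroxyl adds to F7 reversibly, with its configuration retained, to give the all-trans phenolic oxolane bis-silyl ether F8. TBAF then gives 15 directly.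

**Further compounds**
F1 | step 5 | racemic exo,exo-bislactone (10 and its mirror image, equal parts) | COc1cc([C@@H]2OC(=O)[C@@H]3[C@H]2C(=O)O[C@H]3c4cc(OC)c(OC)c(OC)c4)cc(OC)c1OCc5ccccc5.COc1cc([C@H]2OC(=O)[C@H]3[C@@H]2C(=O)O[C@@H]3c4cc(OC)c(OC)c(OC)c4)cc(OC)c1OCc5ccccc5
F2 | step 5 | (3S,3aS,6S,6aS)-bislactone, mirror image of 10 | COc1cc([C@H]2OC(=O)[C@H]3[C@@H]2C(=O)O[C@@H]3c4cc(OC)c(OC)c(OC)c4)cc(OC)c1OCc5ccccc5
F3 | step 4 | sodium (Z)-enolate of 5 | CCOC(=O)/C=C(\[O-])c1cc(OC)c(OC)c(OC)c1.[Na+]
F4 | step 4 | diethyl 2,3-bis(3,4,5-trimethoxybenzoyl)butanedioate | CCOC(=O)C(C(=O)c1cc(OC)c(OC)c(OC)c1)C(C(=O)OCC)C(=O)c1cc(OC)c(OC)c(OC)c1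
F5 | step 4 | diethyl 2,3-bis[4-(benzyloxy)-3,5-dimethoxybenzoyl]butanedioate | CCOC(=O)C(C(=O)c1cc(OC)c(OCc2ccccc2)c(OC)c1)C(C(=O)OCC)C(=O)c1cc(OC)c(OCc2ccccc2)c(OC)c1
F6 | step 8 | (1R,2S,3S,4R)-2,3-bis{[(tert-butyldiphenylsilyl)oxy]methyl}-1-(4-hydroxy-3,5-dimethoxyphenyl)-4-(3,4,5-trimethoxyphenyl)butane-1,4-diol | COc1cc([C@H](O)[C@H](CO[Si](c2ccccc2)(c2ccccc2)C(C)(C)C)[C@@H](CO[Si](c2ccccc2)(c2ccccc2)C(C)(C)C)[C@@H](O)c2cc(OC)c(OC)c(OC)c2)cc(OC)c1O
F7 | step 8 | p-quinone methide derived from F6 | COC1=CC(=C[C@H](CO[Si](c2ccccc2)(c2ccccc2)C(C)(C)C)[C@@H](CO[Si](c2ccccc2)(c2ccccc2)C(C)(C)C)[C@@H](O)c2cc(OC)c(OC)c(OC)c2)C=C(OC)C1=O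
F8 | step 8 | 4-[(2R,3S,4S,5R)-3,4-bis{[(tert-butyldiphenylsilyl)oxy]methyl}-5-(3,4,5-trimethoxyphenyl)oxolan-2-yl]-2,6-dimethoxyphenol | COc1cc([C@@H]2O[C@@H](c3cc(OC)c(OC)c(OC)c3)[C@H](CO[Si](c3ccccc3)(c3ccccc3)C(C)(C)C)[C@H]2CO[Si](c2ccccc2)(c2ccccc2)C(C)(C)C)cc(OC)c1O
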